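**Retrosynthetic overview**
1. The target comes from its 8-O-MOM ether by a mild, late deprotection.
2. The δ-lactone is the only ring that is built (the benzene ring is bought). Cutting C1–O2 gives an open (R)-hydroxy methyl ester.
3. The (R)-carbinol C3 comes from a benzyl dienyl ketone. A CBS reduction sets the only stereocentre.
4. Cutting C3–C4 of the ketone gives a crossed Claisen-type condensation: the laterally lithiated 6-methylsalicylate (a benzylogous ester enolate) is acylated by the C18 (2E,4E)-dienoic Weinreb amide.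
5. The Weinreb amide comes from tetradecanal and 4-phosphonocrotonate (HWE). Crystallising the acid secures the E,E geometry.

Assumption: the stereocentre in the SMILES reads as (3R), and compound 1, LiN(iPr)2 and LiN(SiMe3)2 are bought as such or as solutions.

**Step 1**
Reactants: 1 methyl 2-hydroxy-6-methylbenzoate; 2 chloromethyl methyl ether
Product: 4 methyl 2-(methoxymethoxy)-6-methylbenzoate, via sodium phenoxide 3 (not isolated)
Conditions: NaH (1.2 equiv), DMF, 0 °C; then MOMCl (1.3 equiv), 0 °C → rt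
Reagents that add atoms: chloromethyl methyl ether (2), COCCl
Why: Williamson-type O-alkylation, in which full deprotonation breaks the salicylate hydrogen bond so that the phenoxide is alkylated cleanly and the acidic OH is masked before the strong-base step.

**Step 2**
Reactants: 5 tetradecan-1-ol
Product: 6 tetradecanal
Conditions: TEMPO (0.1 equiv), PhI(OAc)2 (1.1 equiv), CH2Cl2, rt
Reagents that add atoms: none
Why: Oxoammonium (TEMPO) oxidation of a primary alcohol stops at the aldehyde and gives fresh, trimer-free material for the olefination.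

**Step 3**
Reactants: 6 tetradecanal; 7 triethyl (E)-4-phosphonocrotonate
Product: 9 ethyl (2E,4E)-octadeca-2,4-dienoate, via lithiated phosphonate 8 (not isolated)
Conditions: LiN(SiMe3)2 (1.1 equiv), THF, −78 °C; then 6, −78 °C → rt
Reagents that add atoms: triethyl (E)-4-phosphonocrotonate (7), CCOC(=O)/C=C/CP(=O)(OCC)OCC
Why: Vinylogous Horner–Wadsworth–Emmons olefination, in which the stabilised phosphonate anion reacts at the carbon next to phosphorus and gives mainly the new E alkene (about 10:1) while the 2E bond is kept.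

**Step 4**
Reactants: 9 ethyl (2E,4E)-octadeca-2,4-dienoate
Product: 11 (2E,4E)-octadeca-2,4-dienoic acid, via lithium carboxylate 10 (not isolated)
Conditions: LiOH·H2O (3 equiv), THF/MeOH/H2O, rt → 40 °C; 1 M HCl; recrystallise from hexane
Reagents that add atoms: lithium hydroxide, [Li+].[OH-]
Why: Saponification of an unhindered ester gives a crystalline fatty dienoic acid, and recrystallisation removes the minor 4Z isomer so that the diene geometry is fixed before coupling.

**Step 5**
Reactants: 11 (2E,4E)-octadeca-2,4-dienoic acid; 12 N,O-dimethylhydroxylamine hydrochloride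
Product: 14 (2E,4E)-N-methoxy-N-methyloctadeca-2,4-dienamide, via acyl imidazolide 13 (not isolated)
Conditions: 1,1'-carbonyldiimidazole (CDI, 1.2 equiv), CH2Cl2, rt, 1 h; then 12 (1.5 equiv), rt, 12 h
Reagents that add atoms: N,O-dimethylhydroxylamine hydrochloride (12), CNOC.Cl
Why: Amide coupling through the acyl imidazolide is neutral and mild, so the diene neither isomerises nor takes up amine in a conjugate sense.

**Step 6 (key fragment union)**
Reactants: 4 methyl 2-(methoxymethoxy)-6-methylbenzoate (1.5 equiv); 14 (2E,4E)-N-methoxy-N-methyloctadeca-2,4-dienamide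
Product: 17 methyl 2-(methoxymethoxy)-6-[(3E,5E)-2-oxononadeca-3,5-dien-1-yl]benzoate, via lithiated toluate 15 (not isolated), via tetrahedral lithium adduct 16 (not isolated)
Conditions: LiN(iPr)2 (1.55 equiv), THF, −78 °C, 30 min; then 14 in THF, −78 °C, 1 h; AcOH/THF quench at −78 °C
Reagents that add atoms: none
Why: Crossed Claisen-type condensation, in which the benzylogous ester enolate 15 attacks the amide carbonyl in a 1,2 sense and the chelated adduct 16 survives until the cold quench, which rules out over-addition, proton transfer to the product and enolate closure to an isocoumarin (no stereocentre is formed).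

**Step 7**
Reactants: 17 methyl 2-(methoxymethoxy)-6-[(3E,5E)-2-oxononadeca-3,5-dien-1-yl]benzoate
Product: 19 methyl 2-[(2R,3E,5E)-2-hydroxynonadeca-3,5-dien-1-yl]-6-(methoxymethoxy)benzoate, via catechol borate ester 18 (not isolated)
Conditions: (S)-2-methyl-CBS-oxazaborolidine (0.3 equiv), catecholborane (2 equiv), toluene, −78 °C; MeOH, then aq. NaHCO3/NaOH wash
Reagents that add atoms: none
Why: Corey–Bakshi–Shibata reduction, in which the conjugated dienyl arm acts as the large group, so the (S)-catalyst delivers hydride to the Si face (the sense of acetophenone → (R)-1-phenylethanol) and sets (R), while catecholborane at −78 °C leaves diene, ester and MOM untouched.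

**Step 8**
Reactants: 19 methyl 2-[(2R,3E,5E)-2-hydroxynonadeca-3,5-dien-1-yl]-6-(methoxymethoxy)benzoate
Product: 21 (3R)-3-[(1E,3E)-heptadeca-1,3-dien-1-yl]-8-(methoxymethoxy)-3,4-dihydro-1H-isochromen-1-one, via sodium alkoxide 20 (not isolated)
Conditions: NaH (1.1 equiv), THF, 0 °C, 30 min; AcOH quench
Reagents that add atoms: none
Why: Base-induced intramolecular transesterification (lactonisation), in which the alkoxide closes a six-membered ring onto the neighbouring ester and expels methoxide without touching the C3–O bond, so (R) is retained and acid ionisation of the dienylic carbinol is avoided.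

**Step 9**
Reactants: 21 (3R)-3-[(1E,3E)-heptadeca-1,3-dien-1-yl]-8-(methoxymethoxy)-3,4-dihydro-1H-isochromen-1-one
Product: 22 (3R)-3-[(1E,3E)-heptadeca-1,3-dien-1-yl]-8-hydroxy-3,4-dihydro-1H-isochromen-1-one
Conditions: NaHSO4·SiO2, CH2Cl2 (moist), rt
Reagents that add atoms: none
Why: Mild heterogeneous acid hydrolysis of an acetal, in which the phenolic MOM ether next to the lactone carbonyl is the most labile group and cleaves in non-ionising CH2Cl2 under conditions too weak to ionise the dienylic C3–O bond, so the diene geometry and C3 are preserved.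

**Compound list**
1 | methyl 2-hydroxy-6-methylbenzoate | COC(=O)c1c(C)cccc1O | starting material
2 | chloromethyl methyl ether | COCCl | starting material
3 | sodium 2-(methoxycarbonyl)-3-methylphenolate | COC(=O)c1c(C)cccc1[O-].[Na+] | intermediate
4 | methyl 2-(methoxymethoxy)-6-methylbenzoate | COCOc1cccc(C)c1C(=O)OC | intermediate
5 | tetradecan-1-ol | CCCCCCCCCCCCCCO | starting material
6 | tetradecanal | CCCCCCCCCCCCCC=O | intermediate
7 | triethyl (E)-4-phosphonocrotonate | CCOC(=O)/C=C/CP(=O)(OCC)OCC | starting material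
8 | lithiated triethyl 4-phosphonocrotonate | CCOC(=O)/C=C/C([Li])P(=O)(OCC)OCC | intermediate
9 | ethyl (2E,4E)-octadeca-2,4-dienoate | CCCCCCCCCCCCC/C=C/C=C/C(=O)OCC | intermediate
10 | lithium (2E,4E)-octadeca-2,4-dienoate | CCCCCCCCCCCCC/C=C/C=C/C(=O)[O-].[Li+] | intermediate
11 | (2E,4E)-octadeca-2,4-dienoic acid | CCCCCCCCCCCCC/C=C/C=C/C(=O)O | intermediate
12 | N,O-dimethylhydroxylamine hydrochloride | CNOC.Cl | starting material
13 | 1-[(2E,4E)-octadeca-2,4-dienoyl]imidazole | CCCCCCCCCCCCC/C=C/C=C/C(=O)n1ccnc1 | intermediate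
14 | (2E,4E)-N-methoxy-N-methyloctadeca-2,4-dienamide | CCCCCCCCCCCCC/C=C/C=C/C(=O)N(C)OC | intermediate
15 | methyl 2-(lithiomethyl)-6-(methoxymethoxy)benzoate | COCOc1cccc(C[Li])c1C(=O)OC | intermediate
16 | lithium alkoxide of the hemiaminal from 15 and 14 (tetrahedral adduct) | CCCCCCCCCCCCC/C=C/C=C/C(O[Li])(Cc1cccc(OCOC)c1C(=O)OC)N(C)OC | intermediate
17 | methyl 2-(methoxymethoxy)-6-[(3E,5E)-2-oxononadeca-3,5-dien-1-yl]benzoate | CCCCCCCCCCCCC/C=C/C=C/C(=O)Cc1cccc(OCOC)c1C(=O)OC | intermediate
18 | (R)-carbinol 1,3,2-benzodioxaborol-2-yl ether of 19 | CCCCCCCCCCCCC/C=C/C=C/[C@H](OB1Oc2ccccc2O1)Cc1cccc(OCOC)c1C(=O)OC | intermediate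
19 | methyl 2-[(2R,3E,5E)-2-hydroxynonadeca-3,5-dien-1-yl]-6-(methoxymethoxy)benzoate | CCCCCCCCCCCCC/C=C/C=C/[C@H](O)Cc1cccc(OCOC)c1C(=O)OC | intermediate
20 | sodium alkoxide of 19 | CCCCCCCCCCCCC/C=C/C=C/[C@H]([O-])Cc1cccc(OCOC)c1C(=O)OC.[Na+] | intermediate
21 | (3R)-3-[(1E,3E)-heptadeca-1,3-dien-1-yl]-8-(methoxymethoxy)-3,4-dihydro-1H-isochromen-1-one | CCCCCCCCCCCCC/C=C/C=C/[C@H]1Cc2cccc(OCOC)c2C(=O)O1 | intermediate
22 | (3R)-3-[(1E,3E)-heptadeca-1,3-dien-1-yl]-8-hydroxy-3,4-dihydro-1H-isochromen-1-one | CCCCCCCCCCCCC/C=C/C=C/[C@H]1Cc2cccc(O)c2C(=O)O1 | target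

**Totals**
Total step count: 9. Longest linear sequence: 8 steps (5 → 6 → 9 → 11 → 14 → 17 → 19 → 21 → 22).

**Three steps most likely to fail**

Step 6.
- Risk: the soft benzylic anion may add 1,4 or 1,6 to the dienamide, or the base may deprotonate C6 of 14.
- Fallback: an aldol addition followed by oxidation replaces the acylation. It sets out from 9 and 4 and comes back at 17.
- Route: compound 9 is reduced with iBu2AlH (CH2Cl2, −78 °C) to (2E,4E)-octadeca-2,4-dien-1-ol F1. This is oxidised with MnO2 (CH2Cl2, rt) to (2E,4E)-octadeca-2,4-dienal F2. Anion 15, made from 4 as before, adds to the aldehyde carbonyl of F2 at −78 °C in a clean 1,2 vinylogous aldol. A cold AcOH quench keeps racemic methyl 2-[(3E,5E)-2-hydroxynonadeca-3,5-dien-1-yl]-6-(methoxymethoxy)benzoate F3 open. Dess–Martin periodinane with NaHCO3 in CH2Cl2 then oxidises F3 to ketone 17.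

Step 7.
- Risk: the ortho-disubstituted benzyl arm may compete with the dienyl arm as the large group and lower the ee.
- Fallback: a kinetic resolution replaces the asymmetric reduction. It sets out from 17 and comes back at 19.
- Route: Luche reduction (NaBH4, CeCl3·7H2O, MeOH, −78 °C) gives the racemic hydroxy ester already named F3. A Sharpless kinetic resolution follows: Ti(OiPr)4, L-(+)-diisopropyl tartrate, t-BuOOH (0.6 equiv), 4 Å MS, CH2Cl2, −20 °C. It epoxidises only the fast-reacting (S)-enantiomer at the proximal alkene, giving the erythro epoxy alcohol methyl 2-{(2S)-2-hydroxy-2-[(2S,3S)-3-[(1E)-pentadec-1-en-1-yl]oxiran-2-yl]ethyl}-6-(methoxymethoxy)benzoate F4. The slow-reacting (R)-alcohol 19 is recovered by chromatography in high ee at about 55 % conversion.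

Step 9.
- Risk: acid may ionise the dienylic lactone C3–O bond, causing racemisation, allylic shift or elimination.
- Fallback: a self-releasing salicylate acetonide replaces the protecting group that needs acid. It sets out from 1 and 14 and comes back at 22.
- Route: compound 1 is saponified (KOH, aq. EtOH, reflux) to 2-hydroxy-6-methylbenzoic acid F5. This is closed with acetone, (CF3CO)2O and CF3CO2H to 2,2,5-trimethyl-4H-1,3-benzodioxin-4-one F6. Deprotonation of F6 with LiN(iPr)2 at −78 °C and acylation with 14 gives 2,2-dimethyl-5-[(3E,5E)-2-oxononadeca-3,5-dien-1-yl]-4H-1,3-benzodioxin-4-one F7. The same CBS reduction gives 5-[(2R,3E,5E)-2-hydroxynonadeca-3,5-dien-1-yl]-2,2-dimethyl-4H-1,3-benzodioxin-4-one F8. With NaH in THF at 0 °C the alkoxide of F8 attacks the dioxinone carbonyl, acetone leaves, and a buffered quench of the phenoxide gives 22 directly.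

**Further compounds**
F1 | step 6 | (2E,4E)-octadeca-2,4-dien-1-ol | CCCCCCCCCCCCC/C=C/C=C/CO
F2 | step 6 | (2E,4E)-octadeca-2,4-dienal | CCCCCCCCCCCCC/C=C/C=C/C=O
F3 | step 6 | racemic methyl 2-[(3E,5E)-2-hydroxynonadeca-3,5-dien-1-yl]-6-(methoxymethoxy)benzoate | CCCCCCCCCCCCC/C=C/C=C/C(O)Cc1cccc(OCOC)c1C(=O)OC
F4 | step 7 | methyl 2-{(2S)-2-hydroxy-2-[(2S,3S)-3-[(1E)-pentadec-1-en-1-yl]oxiran-2-yl]ethyl}-6-(methoxymethoxy)benzoate | CCCCCCCCCCCCC/C=C/[C@@H]1O[C@H]1[C@@H](O)Cc1cccc(OCOC)c1C(=O)OC
F5 | step 9 | 2-hydroxy-6-methylbenzoic acid | Cc1cccc(O)c1C(=O)O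
F6 | step 9 | 2,2,5-trimethyl-4H-1,3-benzodioxin-4-one | Cc1cccc2OC(C)(C)OC(=O)c12
F7 | step 9 | 2,2-dimethyl-5-[(3E,5E)-2-oxononadeca-3,5-dien-1-yl]-4H-1,3-benzodioxin-4-one | CCCCCCCCCCCCC/C=C/C=C/C(=O)Cc1cccc2OC(C)(C)OC(=O)c12
F8 | step 9 | 5-[(2R,3E,5E)-2-hydroxynonadeca-3,5-dien-1-yl]-2,2-dimethyl-4H-1,3-benzodioxin-4-one | CCCCCCCCCCCCC/C=C/C=C/[C@H](O)Cc1cccc2OC(C)(C)OC(=O)c12
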